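Ring B of this eudesmane is an acetone unit, C7–C8(=O)–C9, held between two ring A positions: C6 on C5 and the quaternary C10. The route rests on that [3+3] disconnection. In one flask dimethyl 3-oxopentanedioate is C-alkylated by 2-(bromomethyl)-3-methylcyclohex-2-enone (C6–C7) and then closes ring B by a 6-endo Michael addition to the enone β-carbon (C9–C10) under a chiral ammonium ion pair that sets C10; C5 equilibrates to the trans fusion. The ring A ketone then becomes the C3=C4 olefin for cis-dihydroxylation, acetone condensation gives the C7 isopropylidene, and a final singlet-oxygen ene reaction turns C6–C7 into the enone double bond while placing the C11 hydroperoxide.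

Key step: step 4

Remark: bicyclic compounds are numbered as eudesmanes (ring A = C1–C5 and C10, ring B = C5–C10, C14 = methyl on C10, C15 = methyl on C4, C11–C13 on C7) and α is the face opposite the C10 methyl; the trans ring fusion is assumed to be the more stable one for the C4-oxo decalin 7, as in 4-oxo-5α-steroids.

Step 1
Reactants: 1 3-methylcyclohex-2-en-1-one
Product: 2 2-iodo-3-methylcyclohex-2-en-1-one
Conditions: I2, pyridine, DMAP (cat.), CH2Cl2, 25 °C
Reagents that add atoms: iodine II
Why: α-Iodination of the enone by conjugate addition of pyridine, iodination of the resulting enolate and loss of pyridine (a Baylis–Hillman-type addition–elimination) should place the handle on the future C5; no stereocenter is involved.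

Step 2
Reactants: 2 2-iodo-3-methylcyclohex-2-en-1-one
Product: 3 2-(hydroxymethyl)-3-methylcyclohex-2-en-1-one
Conditions: Bu3SnCH2OH, Pd(PPh3)4 (5 mol %), dioxane, 90 °C
Reagents that add atoms: (tributylstannyl)methanol OC[Sn](CCCC)(CCCC)CCCC
Why: Stille coupling of the alkenyl iodide, in which the α-oxygenated hydroxymethyl group should transfer from tin in preference to butyl, brings in C6; no stereocenter is involved.

Step 3
Reactants: 3 2-(hydroxymethyl)-3-methylcyclohex-2-en-1-one
Product: 4 2-(bromomethyl)-3-methylcyclohex-2-en-1-one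
Conditions: CBr4, PPh3, CH2Cl2, 0 °C
Reagents that add atoms: carbon tetrabromide BrC(Br)(Br)Br
Why: Appel bromination of the primary allylic alcohol under neutral conditions should give the allylic bromide that is the C6 electrophile of the key step; no stereocenter is involved.

Step 4
Reactants: 4 2-(bromomethyl)-3-methylcyclohex-2-en-1-one, 5 dimethyl 3-oxopentanedioate
Product: 7 dimethyl (4aR,8aS)-8a-methyl-2,5-dioxodecahydronaphthalene-1,3-dicarboxylate (trans-fused; 5α-H and 10β-methyl), via C-alkylated keto diester 6 (not isolated)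
Conditions: Cs2CO3, N-(9-anthracenylmethyl)cinchonidinium or N-(9-anthracenylmethyl)cinchoninium chloride (10 mol %; the pseudoenantiomer that furnishes 7), toluene, 0 °C then 40 °C
Reagents that add atoms: none
Why: Proposed new method: the ammonium enolate of 5 displaces the allylic bromide of 4 (SN2 at CH2Br, C6–C7) to give 6, whose other enolisable CH2 then adds to the β-carbon of the ring A enone, the future C10 (C9–C10), and the ring A enolate so formed is protonated at C5. The closest known reaction types are the [3+3] α,α'-annulation of 1,3-acetonedicarboxylates with 2-(halomethyl)acrylates and Morita–Baylis–Hillman acetates, the carbonate-mediated intramolecular Michael addition of β-keto esters to 3-alkylcyclohexenones that builds angular quaternary carbons, and cinchona phase-transfer Michael additions of β-keto esters; catalyst control over a β,β-disubstituted acceptor is the new element. Ring B closes in the 6-endo-trig mode. C10 is set by the catalyst, whose cation pairs with the enolate while its free hydroxyl binds the C4 carbonyl so that one face of C10 is open (the salt that gives the required sense is chosen by trial); C5 is set under thermodynamic control, since it is α to the C4 ketone and should epimerise to the trans-fused decalone, and the two ester-bearing carbons are labile and erased in step 7. The step needs mono-C-alkylation (excess of 5, soft doubly stabilised enolate, primary allylic bromide), Michael rather than aldol addition at C4 (the aldol is reversible) and C- rather than O-attack at C10 (an oxa-Michael adduct reverts); the symmetry of 5 makes both possible orders of bond formation (SN2 then Michael, or SN2' at C10 then Michael at C6) converge on the same product.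

Step 5
Reactants: 7 dimethyl (4aR,8aS)-8a-methyl-2,5-dioxodecahydronaphthalene-1,3-dicarboxylate
Product: 8 dimethyl (4aR,8aS)-8a-methyl-2-oxo-5-(trifluoromethylsulfonyloxy)-1,2,3,4,4a,7,8,8a-octahydronaphthalene-1,3-dicarboxylate (the C3=C4 enol triflate)
Conditions: KN(SiMe3)2 (2.1 equiv), THF, −78 °C; PhNTf2 (1.05 equiv), −78 to 0 °C; aq. NH4Cl
Reagents that add atoms: N-phenylbis(trifluoromethanesulfonimide) O=S(=O)(N(c1ccccc1)S(=O)(=O)C(F)(F)F)C(F)(F)F
Why: Kinetic enol triflate formation: the first equivalent of base is absorbed by the acidic tricarbonyl unit, which is thereby masked as a poorly nucleophilic delocalised enolate, the second should remove a C3 proton in preference to the hindered C5 methine, and the more reactive ketone enolate is O-sulfonylated, so the double bond is fixed at C3=C4 while C5 and C10 are untouched.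

Step 6
Reactants: 8 the C3=C4 enol triflate
Product: 9 dimethyl (4aS,8aS)-5,8a-dimethyl-2-oxo-1,2,3,4,4a,7,8,8a-octahydronaphthalene-1,3-dicarboxylate
Conditions: Me2Zn (3 equiv), Pd(dppf)Cl2 (5 mol %), THF, 50 °C
Reagents that add atoms: dimethylzinc C[Zn]C
Why: Negishi coupling of the alkenyl triflate with Me2Zn should place the C15 methyl on C4 (the acidic enol merely consumes one equivalent of the zinc reagent); no stereocenter is affected.

Step 7
Reactants: 9 dimethyl (4aS,8aS)-5,8a-dimethyl-2-oxo-1,2,3,4,4a,7,8,8a-octahydronaphthalene-1,3-dicarboxylate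
Product: 10 (4aR,8aR)-5,8a-dimethyl-3,4,4a,7,8,8a-hexahydronaphthalen-2(1H)-one (11,12,13-trinoreudesm-3-en-8-one)
Conditions: LiCl, H2O, DMSO, 150 °C
Reagents that add atoms: none
Why: Krapcho dealkoxycarbonylation under neutral conditions should remove both activating esters and free the C8 ketone without moving the trisubstituted C3=C4 double bond or touching C5 and C10.

Step 8
Reactants: 10 11,12,13-trinoreudesm-3-en-8-one
Product: 11 11-hydroxyeudesm-3-en-8-one
Conditions: LiN(i-Pr)2, THF, −78 °C; acetone; AcOH, −78 °C
Reagents that add atoms: acetone CC(C)=O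
Why: Kinetic deprotonation should occur at C7 because C9 is neopentylic (next to quaternary C10), and the lithium enolate adds to acetone in an aldol reaction whose cold acidic quench forestalls the retro-aldol; the configuration at C7 is immaterial because it is erased in step 9.

Step 9
Reactants: 11 11-hydroxyeudesm-3-en-8-one
Product: 13 eudesma-3,7(11)-dien-8-one, via tertiary mesylate 12 (not isolated)
Conditions: MsCl, Et3N, CH2Cl2, 0 °C; then DBU, 25 °C
Reagents that add atoms: none
Why: Mesylation of the tertiary carbinol and E1cB elimination through the C8 enolate, with DBU equilibrating any isopropenyl isomer into conjugation, should give the tetrasubstituted 7(11)-enone; no stereocenter is set.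

Step 10
Reactants: 13 eudesma-3,7(11)-dien-8-one
Product: 14 (3R,4S,5R,10R)-3,4-dihydroxyeudesm-7(11)-en-8-one (3α,4α-diol)
Conditions: OsO4 (2 mol %), N-methylmorpholine N-oxide, acetone–H2O, 25 °C
Reagents that add atoms: osmium tetroxide O=[Os](=O)(=O)=O; N-methylmorpholine N-oxide C[N+]1([O-])CCOCC1; water O
Why: Catalytic OsO4 cis-dihydroxylation should take the electron-rich trisubstituted C3=C4 olefin in preference to the electron-poor tetrasubstituted enone olefin and add from the α face, opposite the axial C10 methyl that is 1,3-diaxial to C4, which sets C3 (3α-OH) and C4 (4α-OH, 4β-methyl) together.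

Step 11
Reactants: 14 3α,4α-dihydroxyeudesm-7(11)-en-8-one, 15 angelic acid
Product: 16 3α-angeloyloxy-4α-hydroxyeudesm-7(11)-en-8-one
Conditions: 15, 2,4,6-trichlorobenzoyl chloride, Et3N, toluene, 25 °C; then 14, 80 °C
Reagents that add atoms: none
Why: Yamaguchi esterification through the mixed anhydride should acylate the secondary 3α-hydroxyl only (the tertiary 4α-hydroxyl does not react), and the absence of nucleophilic catalysts avoids the addition–elimination that isomerises the angeloyl (Z) unit to tigloyl; C3 keeps its configuration because its C–O bond is not broken.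

Step 12
Reactants: 16 3α-angeloyloxy-4α-hydroxyeudesm-7(11)-en-8-one
Product: 17 (3R,4S,5R,10R)-3α-angeloyloxy-4α-hydroxy-11-hydroperoxyeudesm-6-en-8-one (target)
Conditions: O2, visible light, 5,10,15,20-tetraphenylporphyrin (cat.), CH2Cl2, 0 °C
Reagents that add atoms: dioxygen O=O
Why: Schenck ene reaction of singlet oxygen with the s-cis enone: by the geminal rule hydrogen should be abstracted from the ring CH2 (C6) on the α-carbon, oxygen bonds to C11 and the double bond moves to C6=C7 in conjugation with C8=O, while the electron-poor angelate olefin reacts far more slowly; no stereocenter is created (C11 carries two methyls) and C5 is untouched.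

Compound list
1 | 3-methylcyclohex-2-en-1-one | CC1=CC(=O)CCC1 | starting material
2 | 2-iodo-3-methylcyclohex-2-en-1-one | CC1=C(I)C(=O)CCC1 | intermediate
3 | 2-(hydroxymethyl)-3-methylcyclohex-2-en-1-one | CC1=C(CO)C(=O)CCC1 | intermediate
4 | 2-(bromomethyl)-3-methylcyclohex-2-en-1-one | CC1=C(CBr)C(=O)CCC1 | intermediate
5 | dimethyl 3-oxopentanedioate (dimethyl 1,3-acetonedicarboxylate) | COC(=O)CC(=O)CC(=O)OC | starting material
6 | dimethyl 2-[(2-methyl-6-oxocyclohex-1-en-1-yl)methyl]-3-oxopentanedioate (racemic at its enolisable CH; not isolated) | CC1=C(CC(C(=O)OC)C(=O)CC(=O)OC)C(=O)CCC1 | intermediate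
7 | dimethyl (4aR,8aS)-8a-methyl-2,5-dioxodecahydronaphthalene-1,3-dicarboxylate (trans-fused, 5α-H, 10β-methyl; the ester-bearing C7 and C9 are labile and partly enolised, drawn 7β,9β) | C1CC[C@]2(C)[C@@H](C(=O)OC)C(=O)[C@@H](C(=O)OC)C[C@H]2C1=O | intermediate
8 | dimethyl (4aR,8aS)-8a-methyl-2-oxo-5-(trifluoromethylsulfonyloxy)-1,2,3,4,4a,7,8,8a-octahydronaphthalene-1,3-dicarboxylate | C1CC[C@]2(C)[C@@H](C(=O)OC)C(=O)[C@@H](C(=O)OC)C[C@H]2C(OS(=O)(=O)C(F)(F)F)=1 | intermediate
9 | dimethyl (4aS,8aS)-5,8a-dimethyl-2-oxo-1,2,3,4,4a,7,8,8a-octahydronaphthalene-1,3-dicarboxylate | C1CC[C@]2(C)[C@@H](C(=O)OC)C(=O)[C@@H](C(=O)OC)C[C@H]2C(C)=1 | intermediate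
10 | (4aR,8aR)-5,8a-dimethyl-3,4,4a,7,8,8a-hexahydronaphthalen-2(1H)-one (11,12,13-trinoreudesm-3-en-8-one; 5α-H, 10β-methyl) | C1CC[C@]2(C)CC(=O)CC[C@H]2C(C)=1 | intermediate
11 | 11-hydroxyeudesm-3-en-8-one (7α-H drawn) | C1CC[C@]2(C)CC(=O)[C@@H](C(C)(C)O)C[C@H]2C(C)=1 | intermediate
12 | 11-(methylsulfonyloxy)eudesm-3-en-8-one (not isolated) | C1CC[C@]2(C)CC(=O)[C@@H](C(C)(C)OS(C)(=O)=O)C[C@H]2C(C)=1 | intermediate
13 | eudesma-3,7(11)-dien-8-one (selina-3,7(11)-dien-8-one) | C1CC[C@]2(C)CC(=O)C(=C(C)C)C[C@H]2C(C)=1 | intermediate
14 | (3R,4S,5R,10R)-3,4-dihydroxyeudesm-7(11)-en-8-one (3α,4α-diol) | O[C@@H]1CC[C@]2(C)CC(=O)C(=C(C)C)C[C@H]2[C@]1(C)O | intermediate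
15 | angelic acid, (Z)-2-methylbut-2-enoic acid | C/C=C(/C)C(=O)O | starting material
16 | 3α-angeloyloxy-4α-hydroxyeudesm-7(11)-en-8-one | C/C=C(/C)C(=O)O[C@@H]1CC[C@]2(C)CC(=O)C(=C(C)C)C[C@H]2[C@]1(C)O | intermediate
17 | (3R,4S,5R,10R)-3α-angeloyloxy-4α-hydroxy-11-hydroperoxyeudesm-6-en-8-one | C/C=C(/C)C(=O)O[C@@H]1CC[C@]2(C)CC(=O)C(C(C)(C)OO)=C[C@H]2[C@]1(C)O | target

Total step count: 12. Longest linear sequence: 12 steps (1 to 17).

Steps most likely to fail

Step 4. The ion pair may not discriminate the two faces of C10 well enough, reversible Michael addition may erode the enantiomeric purity, and 4 may be lost to vinylogous dehydrobromination or to double alkylation of 5. The fallback replaces catalyst control by a covalent auxiliary and separation of diastereomers, all by known chemistry. It sets out from 4 and 5: 5 is transesterified with (1R,2S,5R)-menthol (DMAP cat., toluene, reflux, methanol distilled off) to bis[(1R,2S,5R)-menthyl] 3-oxopentanedioate F1. F1 and 4 are taken through the same alkylation–Michael cascade under achiral conditions (Cs2CO3, MeCN, 25 to 50 °C). This should give bis[(1R,2S,5R)-menthyl] (4aR,8aS)-8a-methyl-2,5-dioxodecahydronaphthalene-1,3-dicarboxylate F2 together with its diastereomer of (4aS,8aR) decalin core F3, which are separated by chromatography or crystallisation. Heating F2 with a large excess of methanol (DMAP cat., toluene, sealed tube, 110 °C; β-keto ester transesterification) returns the route at 7.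

Step 5. The tricarbonyl enolate may be sulfonylated as well, or proton transfer may lead to the C4=C5 enol triflate. The fallback tells the two ketones apart by protection instead of by enolate reactivity. It sets out from 7: Krapcho removal of both esters (LiCl, wet DMSO, 150 °C) gives trans-fused 10-methyldecalin-4,8-dione F4. The C8 ketone, which has no α-branching, is ketalised selectively (ethane-1,2-diol 1.1 equiv, pyridinium p-toluenesulfonate, benzene, reflux) to the 8,8-ethylenedioxy-4-ketone F5. Kinetic enolisation (LiN(i-Pr)2, THF, −78 °C; PhNTf2) then gives the C3=C4 enol triflate F6 with no competing acidic site, and Negishi methylation (Me2Zn, Pd(dppf)Cl2) gives the 8,8-ethylenedioxy-4-methyl-3-ene F7. Mild hydrolysis (pyridinium p-toluenesulfonate, wet acetone) returns the route at 10.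

Step 11. Acylation of the axial, hindered 3α-hydroxyl may be slow, and the angeloyl unit may isomerise to tigloyl during the long heating. The fallback builds the Z-olefin on the ester instead of carrying it through the acylation. 2-[Bis(2,2,2-trifluoroethoxy)phosphoryl]propanoic acid F8 is made by mild saponification (LiOH, THF–H2O, 0 °C) of its commercial ethyl ester. Setting out from 14, esterification with F8 (N,N'-diisopropylcarbodiimide, DMAP cat., CH2Cl2) gives the 3α-phosphonopropanoate F9. A Still–Gennari olefination with acetaldehyde (KN(SiMe3)2, 18-crown-6, THF, −78 °C) should then form the (Z)-2-methylbut-2-enoate and return the route at 16.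

Further compounds
F1 | step 4 | bis[(1R,2S,5R)-2-isopropyl-5-methylcyclohexyl] 3-oxopentanedioate | O=C(CC(=O)O[C@@H]1C[C@H](C)CC[C@H]1C(C)C)CC(=O)O[C@@H]1C[C@H](C)CC[C@H]1C(C)C
F2 | step 4 | bis[(1R,2S,5R)-menthyl] (4aR,8aS)-8a-methyl-2,5-dioxodecahydronaphthalene-1,3-dicarboxylate | C1CC[C@]2(C)[C@@H](C(=O)O[C@@H]3C[C@H](C)CC[C@H]3C(C)C)C(=O)[C@@H](C(=O)O[C@@H]3C[C@H](C)CC[C@H]3C(C)C)C[C@H]2C1=O
F3 | step 4 | bis[(1R,2S,5R)-menthyl] (4aS,8aR)-8a-methyl-2,5-dioxodecahydronaphthalene-1,3-dicarboxylate (diastereomer of F2) | C1CC[C@@]2(C)[C@H](C(=O)O[C@@H]3C[C@H](C)CC[C@H]3C(C)C)C(=O)[C@H](C(=O)O[C@@H]3C[C@H](C)CC[C@H]3C(C)C)C[C@@H]2C1=O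
F4 | step 5 | trans-fused 10-methyldecalin-4,8-dione (5α-H, 10β-methyl) | C1CC[C@]2(C)CC(=O)CC[C@H]2C1=O
F5 | step 5 | 8,8-ethylenedioxy-10-methyl-trans-decalin-4-one | C1CC[C@]2(C)CC3(OCCO3)CC[C@H]2C1=O
F6 | step 5 | 8,8-ethylenedioxy-10-methyl-trans-decal-3-en-4-yl trifluoromethanesulfonate | C1CC[C@]2(C)CC3(OCCO3)CC[C@H]2C(OS(=O)(=O)C(F)(F)F)=1
F7 | step 5 | 8,8-ethylenedioxy-11,12,13-trinoreudesm-3-ene | C1CC[C@]2(C)CC3(OCCO3)CC[C@H]2C(C)=1
F8 | step 11 | 2-[bis(2,2,2-trifluoroethoxy)phosphoryl]propanoic acid | CC(C(=O)O)P(=O)(OCC(F)(F)F)OCC(F)(F)F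
F9 | step 11 | 3α-{2-[bis(2,2,2-trifluoroethoxy)phosphoryl]propanoyloxy}-4α-hydroxyeudesm-7(11)-en-8-one (epimers at the phosphonate carbon) | CC(C(=O)O[C@@H]1CC[C@]2(C)CC(=O)C(=C(C)C)C[C@H]2[C@]1(C)O)P(=O)(OCC(F)(F)F)OCC(F)(F)F
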